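(The numbers of this flask were drawn at random within sensible limits; the flask was simulated.)

Follow the substrate to its branch and ask what fraction of it ever reaches target.

    intermediate C → target (k1 = 0.15 s⁻¹)
    capture agent + intermediate C → trapped intermediate (k2 = 130 M⁻¹ s⁻¹)
    reagent + intermediate A → intermediate D (k3 = 79 M⁻¹ s⁻¹)
    substrate ⇌ intermediate B (K4 = 2.7, k4 = 0.26 s⁻¹)
    substrate → intermediate A (k5 = 0.58 s⁻¹)
    crystals ⇌ target, rate k6*(cs6 - [target]) while solid is left; crystals form when [target] > cs6 (cs6 = 0.078 mM, k6 = 2.2 s⁻¹)
    reagent + intermediate D → side product (k7 = 220 M⁻¹ s⁻¹)
    target → over-reaction product (k8 = 3.8 × 10⁻⁴ s⁻¹)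
    substrate ⇌ intermediate C (K9 = 0.45, k9 = 0.011 s⁻¹)

| setting | midnight | dawn | dusk |
|---|---|---|---|
| substrate | 2.0 mM | 2.0 mM | 2.0 mM |
| reagent | 2.40 mM | 7.20 mM | 22.0 mM |
| capture agent | 0.200 mM | 0.200 mM | 0.200 mM |
| time | 50 s | 50 s | 50 s |

* which of the two there is more of at the end, midnight (target / side product)
* which of the two there is more of at the end, dawn (target / side product)
* which of the two there is more of at the end, dusk (target / side product)
* final target, as a percentage of the substrate charged, in midnight
* final target, as a percentage of the substrate charged, in dawn
* final target, as a percentage of the substrate charged, in dusk

- amounts and yields of target count crystals too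
- given per volume of solution although it is solid: crystals
- run time (midnight): 50 s

Target's curve starts with zero slope, for target is made from intermediate C and none is charged. Substrate falls first, with a time of 1.18 s, and that is the first knee. Intermediate A takes substrate 52.7 times faster than intermediate C does, so a first round of the reckoning made here gives 1.86% for target.

Put back what intermediate C does next. It leaves at 0.200 s⁻¹, of which 0.15 s⁻¹ goes to target, 0.0260 s⁻¹ to trapped intermediate and 0.0244 s⁻¹ back to substrate, which then chooses again. The net drain through intermediate C is 0.00966 s⁻¹, so substrate is lost for good at 0.590 s⁻¹. That gives 1.40% as the target share, the fraction of the charged substrate that ends as target once the branches are taken, in the trade a branching ratio. The share contains no reagent term, since reagent reacts after the branch, with intermediate A and intermediate D. Solubility stands at 3.90% of the charge, above the share, so the reckoning expects no crystals.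

Intermediate B delays the level. It returns at 0.0963 s⁻¹, and a first estimate of the slow rate is 0.0668 s⁻¹. Put back once, this becomes 0.0643 s⁻¹, so the second knee lies near 15.5 s. The slow phase opens with 35.7% of the charge in substrate and intermediate B together and keeps 1.43% of the charge unfinished at the end. With the slight loss to over-reaction product, 1.35% is the level, so the reckoned target is 1.35% in midnight, 1.35% in dawn and 1.35% in dusk.

Each side product costs two reagent, so reagent in midnight is the limiting reagent, capping side product at 60.0% of the substrate. The larger is then side product in midnight, side product in dawn and side product in dusk.

The forecast names side product, side product and side product for midnight, dawn and dusk, with target at 1.36%, 1.36% and 1.36%: “Reagent acts only downstream of that irreversible branch”.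

The simulation gives side product, side product and side product, with target at 1.35%, 1.35% and 1.35%. A neighbour of dawn charged with 8.0 mM of substrate has its solubility at 0.975% of the charge, below the share, and it ends with 1.36% of target, of which 0.382% stands as crystals. Dusk is not at rest at 50 s: substrate and intermediate B still hold 1.43%, worth 0.0199% more target at the share. Left to ten times the time, over-reaction product acts on, which computes to 1.15%, and dusk stands at 1.16% of target at 500 s.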